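A small charge of Sbt, 120 mM against 180 mM of Ptn in the larch run, makes Sbt the limiting reagent, so I reckon with what has not become Pdt and not with what has.

in all of them: Sbt 120 mM; Ctl 6.00 mM
- larch: Ptn 180 mM
- elm: Ptn 270 mM
- oak: Ptn 370 mM; time 34 h

| larch run: time / h | larch run: [Pdt] / mM | elm run: time / h | elm run: [Pdt] / mM |
|---|---|---|---|
| 4.2 | 25.4 | 4.2 | 38.9 |
| 8.5 | 44.1 | 8.5 | 66.3 |
| 13 | 55.9 | 13 | 78.0 |
| 17 | 61.8 | 17 | 82.5 |
| 21 | 66.7 | 21 | 83.9 |
| 26 | 70.0 | 26 | 84.6 |
| 30 | 70.9 | 30 | 85.7 |
| 34 | 72.2 | 34 | 85.1 |

(readings scatter by 0.6 mM)

- how the opening rate goes with [Ptn] round the charge of the larch run: the exponent of the rate at two percent of Sbt gone to Pdt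
- Pdt in the oak run at 34 h, as a share of the Sbt charged

- Overall: Sbt + Ptn -> Pdt, with Ctl as catalyst.
- Constant volume, constant temperature.
- "The second partner" is Ptn.
- An order is taken over about fifteen percent of the charge, up and down.

At 34 h the readings put the lack, the share of the Sbt charge not found as Pdt, at 39.8% in the larch run and at 29.1% in the elm run. The larch run then still holds 0.108 M of Ptn, more than the 0.0478 M of Sbt not found as Pdt, so its lack is not a shortage of Ptn, and yet the elm run, with more Ptn, lacks less. The earliest readings, 25.4 mM and 38.9 mM at 4.2 h, give an order in Ptn of 1.05, which I take as my estimate for the opening rate. I suppose that Pdt forms at a rate near the first power of cPtn while some loss of Sbt ignores Ptn, and as a working assumption I let the lack run as a straight line in the reciprocal of the charged cPtn. I take the slope of that line through the two runs, 58.0 mM, and call it the Ptn leverage, the lack removed per unit of reciprocal charged cPtn.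

Now I turn the question round. For the oak run to turn its whole charge into Pdt, its lack would have to fall by the full 29.1% below the elm run, but the leverage gives a fall of 5.8 percentage points, which is much less. The elm readings at 26 h and 34 h differ by 0.500 mM, within the scatter, and I take the oak run, with more Ptn, to have levelled off as well. So I expect a lack of 23.3% and a yield of 76.7%.

The forecast takes the levelling off for “a reversible reaction” and gives an order of 1.1 and a yield of 79%, above my figure.

The oak run gives 77.5% of its Sbt charge as Pdt at 34 h, and the exponent round the larch charge is 1.1.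

    2 Ctl ⇌ Ctl2, settled at all times (516.0 /M)
    Ctl + Sbt + Ptn → Pdt + Ctl (137.2 /M²/h)
    Sbt + Ptn + Pdt → 2 Pdt (10.91 /M²/h)
    2 Sbt → L (0.4824 /M/h)

Beside the catalysed step with 137 /M²/h, the scheme holds a loss of Sbt to L, in which Ptn takes no part, with 0.482 /M/h. The oak lack is 22.5%. From the elm reading to the oak run the leverage gave a fall of 5.8 points, and the fall from that reading to the oak value is 6.6 points.

The earlier runs and the new flask were generated by integration with made-up constants.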